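**Assumption:** guaiane numbering is used. Unprimed atoms are the cyclopentene half (first half of the target SMILES) and primed atoms are the norbornanone half. α is the face carrying H‑1 and H‑7. (–)-α‑Santonin is taken as commercially available.

## Retrosynthetic overview
1. The C10 and C10′ carbinols come last, from a 10,10′‑diketone plus "Me⁻" attacking the open face. The diketone comes from two exocyclic methylenes that are carried through the route, so no protecting groups are needed.
2. Key cut, replacing the biomimetic [4+2]: only C3–C5′ of the norbornanone is broken. It is formed by a Lewis‑acid ene‑type conjugate cyclisation of a Δ3 alkene (half A) onto the enone of half B.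
3. The Δ3,5αH half comes from allylic‑diazene reductive transposition of one enone in a C2‑symmetric bis‑enone (desymmetrisation).
4. C2–C2′ comes from oxidative homocoupling of the α′‑enolate of a single guaianolide enone.
5. That enone comes from α‑santonin by the photochemical 6/6→5/7 rearrangement. Ring order: 5/7/lactone of each half (step 1), then the C2–C2′ link (step 3), then the bicyclo[2.2.1] ring (step 6).

## Route

**Step 1**
Reactants: 1, (–)-α‑santonin
Product: 2, isophotosantonic lactone (10α‑hydroxy‑3‑oxo‑1αH‑guai‑4‑en‑12,6α‑olide)
Conditions: hν (medium‑pressure Hg lamp, Pyrex), AcOH–H2O 1:1, reflux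
Reagents that add atoms: water, O
Why: This is the type‑A cross‑conjugated cyclohexadienone photorearrangement: C1–C5 bonding gives a cyclopropyl oxyallyl zwitterion, and water opens C5–C10 with inversion, which fixes H‑1 as α while C6, C7 and C11 stay untouched.

**Step 2**
Reactants: 2
Product: 3, 3‑oxo‑1αH‑guaia‑4,10(14)‑dien‑12,6α‑olide (exocyclic methylene at C10)
Conditions: SOCl2, pyridine, 0 °C; a minor Δ9 isomer is removed on AgNO3–SiO2
Reagents that add atoms: none
Why: This is an E2 dehydration through the chlorosulfite, and because the equatorial 10α‑O has no antiperiplanar ring hydrogen and H‑1 is syn to it, the proton is lost from the methyl group to give the exocyclic alkene.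

**Step 3**
Reactants: 3 (2 equiv)
Product: 4, C2‑symmetric bis‑enone with a new C2–C2′ bond that is α on both cyclopentenones (H‑2 and H‑2′ β)
Conditions: LDA (1.05 equiv), THF, –78 °C; then anhydrous CuCl2, DMF, –78 → –20 °C
Reagents that add atoms: none
Why: Kinetic α′‑deprotonation followed by oxidative enolate homocoupling (as used to dimerise carvone‑type cross‑conjugated enolates) joins each C2 on the face anti to C10, and this trans,trans isomer is also the thermodynamic one at these epimerisable centres, so C2 and C2′ are set.

**Step 4**
Reactants: 4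
Product: 5, mono‑N‑tosylhydrazone of 4 at C3
Conditions: TsNHNH2 (1.0 equiv), PPTS (cat.), EtOH–THF, 45 °C; recovered 4 is recycled
Reagents that add atoms: p‑toluenesulfonyl hydrazide, Cc1ccc(cc1)S(=O)(=O)NN
Why: This is a hydrazone condensation, and because the two ketones are homotopic any mono‑adduct is the same compound, so the only loss is statistical; the ring‑locked s‑trans enone cannot close to a pyrazoline.

**Step 5**
Reactants: 5
Product: 6, an unsymmetrical dimer in which half A is now the 1αH,5αH‑guaia‑3,10(14)‑diene and is bonded through C2 (α) to C2′ of the unchanged enone half B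
Conditions: catecholborane (3 equiv), CHCl3, –10 → 0 °C; then NaOAc·3H2O, 60 °C
Reagents that add atoms: none
Why: This is the enone tosylhydrazone reduction with allylic diazene rearrangement: hydride attacks C3 from the β face (anti to the C2 substituent), and the α‑diazene delivers H suprafacially to C5 (5αH) while moving the alkene to C3=C4; the s‑trans enone, lactones and 1,1‑disubstituted alkenes do not react with catecholborane at 0 °C.

**Step 6 (key step)**
Reactants: 6
Product: 7, the caruifolin B skeleton with C10=CH2 and C10′=CH2 (C3–C5′ bond formed, Δ4(5) alkene, C3′ ketone, exo 4′‑CH3)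
Conditions: MeAlCl2 (4 equiv), CH2Cl2, –78 → 0 °C; Rochelle salt work‑up; then DBU (cat.), CH2Cl2, rt
Reagents that add atoms: none
Why: Proposed new method: the Al‑complexed enone is attacked at C5′ by C3 of the trisubstituted alkene, which is the only carbon within reach (Markovnikov, five‑membered closure, α face of both rings as enforced by the α,α C2–C2′ link), giving a tertiary C4 cation paired with an aluminium enolate; H‑5α is the only β‑hydrogen on the enolate face, so internal proton transfer gives the Δ4(5) alkene and endo H‑4′, and DBU secures the thermodynamic exo methyl because an endo methyl would collide with C4/C15; the closest known chemistry is the alkylaluminium‑halide‑promoted intramolecular ene/conjugate cyclisation of alkenes onto enones and the π‑route to norbornyl systems, and C3, C5′ and C4′ are set here.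

**Step 7**
Reactants: 7
Product: 8, the 14,14′‑dinor‑10,10′‑dioxo compound (triketone bis‑lactone)
Conditions: K2OsO4·2H2O (5 mol %), NaIO4 (6 equiv), 2,6‑lutidine, dioxane–H2O 3:1, rt
Reagents that add atoms: OsO4, O=[Os](=O)(=O)=O; NaIO4, [Na+].[O-]I(=O)(=O)=O
Why: This is a Lemieux–Johnson cleavage in which the two exposed 1,1‑disubstituted alkenes are osmylated much faster than the buried tetrasubstituted C4=C5, and the buffered neutral medium avoids enolisation at C1.

**Step 8**
Reactants: 8
Product: 9, caruifolin B
Conditions: MeLi/CeCl3 (3 equiv MeCeCl2), THF, –78 °C; aq NH4Cl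
Reagents that add atoms: methyllithium, [Li]C
Why: This is a non‑basic organocerium 1,2‑addition in which both C10 carbonyls are attacked along the open equatorial α trajectory (syn to H‑1 or H‑1′), because the β face of C10′ lies over the C3′–C4′ bridge and that of C10 is screened by H‑2β and H‑6β, so CH3 ends α and OH ends β at both centres; C3′=O is blocked on the exo face by C10′/C15′ and on the endo face by ring A, and the lactones react more slowly at –78 °C.

## Compound list
1 | (–)-α‑santonin | C[C@H]1[C@@H]2CC[C@]3(C=CC(=O)C(=C3[C@H]2OC1=O)C)C | starting material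
2 | isophotosantonic lactone | CC1=C2[C@H]3OC(=O)[C@@H](C)[C@@H]3CC[C@@](C)(O)[C@@H]2CC1=O | intermediate
3 | 3‑oxo‑1αH‑guaia‑4,10(14)‑dien‑12,6α‑olide | CC1=C2[C@H]3OC(=O)[C@@H](C)[C@@H]3CCC(=C)[C@@H]2CC1=O | intermediate
4 | 2α,2′α‑linked C2‑symmetric bis‑enone | CC1=C2[C@H]3OC(=O)[C@@H](C)[C@@H]3CCC(=C)[C@@H]2[C@H](C1=O)[C@H]4C(=O)C(C)=C5[C@H]6OC(=O)[C@@H](C)[C@@H]6CCC(=C)[C@H]45 | intermediate
5 | mono‑tosylhydrazone of 4 | CC1=C2[C@H]3OC(=O)[C@@H](C)[C@@H]3CCC(=C)[C@@H]2[C@H](C1=NNS(=O)(=O)c7ccc(C)cc7)[C@H]4C(=O)C(C)=C5[C@H]6OC(=O)[C@@H](C)[C@@H]6CCC(=C)[C@H]45 | intermediate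
6 | Δ3,5αH half A / enone half B dimer | CC1=C[C@H]([C@H]4C(=O)C(C)=C5[C@H]6OC(=O)[C@@H](C)[C@@H]6CCC(=C)[C@H]45)[C@@H]2[C@H]1[C@H]3OC(=O)[C@@H](C)[C@@H]3CCC2=C | intermediate
7 | 10(14),10′(14′)‑bis‑methylene norbornanone | CC1=C2[C@H]3OC(=O)[C@@H](C)[C@@H]3CCC(=C)[C@@H]2[C@H]2[C@H]3C(=O)[C@H](C)[C@]4([C@@H]3C(=C)CC[C@H]3[C@H](C)C(=O)O[C@@H]34)[C@@H]12 | intermediate
8 | 14,14′‑dinor‑3′,10,10′‑trione | CC1=C2[C@H]3OC(=O)[C@@H](C)[C@@H]3CCC(=O)[C@@H]2[C@H]2[C@H]3C(=O)[C@H](C)[C@]4([C@@H]3C(=O)CC[C@H]3[C@H](C)C(=O)O[C@@H]34)[C@@H]12 | intermediate
9 | caruifolin B | CC1=C2[C@H]3OC(=O)[C@@H](C)[C@@H]3CC[C@](C)(O)[C@@H]2[C@H]2[C@H]3C(=O)[C@H](C)[C@]4([C@@H]3[C@@](C)(O)CC[C@H]3[C@H](C)C(=O)O[C@@H]34)[C@@H]12 | target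

## Summary
**Total steps:** 8. **Longest linear sequence:** 8 (one monomer, used twice in step 3).

**Three steps most likely to fail, each with a fallback that changes the approach**
1. **Step 6.** The bridging closure is onto a tetrasubstituted enone, and proton loss could give the wrong alkene or the cation could rearrange. Fallback: abandon the stepwise union. Convert 3 into its 3‑silyloxy‑2,4‑diene (LDA/TBSCl) and into the 2,4‑cyclopentadiene (Luche reduction, then allylic selenide and selenoxide elimination). Join the two by a thermal or high‑pressure endo [4+2] to reach 7, then continue with steps 7 and 8.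
2. **Step 3.** The intermolecular coupling joins two hindered secondary α′ carbons, and γ‑deprotonation at the doubly allylic C1–H could compete. Fallback: make the coupling intramolecular. Trap two enolates on iPr2SiCl2 to give the bis(dienoxy)silane and oxidise it with CAN/NaHCO3, so that C2–C2′ forms within the tether.
3. **Step 8.** Facial selectivity at C10 of half A may be modest, the β,γ‑unsaturated ketone may enolise, and C3′=O may compete. Fallback: do not cleave the alkenes. Hydrate 7 by anti‑addition instead, using NBS/H2O (Br⁺ on the open α face, water or the C3′ carbonyl oxygen delivering O from the β face), followed by radical debromination with Bu3SnH.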